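Briarane numbering: C1 is the quaternary ring-fusion carbon, C2–C9 run round the ten-membered ring to the ring-fusion CH C10, C11–C14 complete cyclohexene ring A, and C17–C19 with O7 form the γ-lactone. Methyls: C15 (on C1), C16 (C5), C18 (C17), C20 (C11).
Cuts, in order: lactone C19–O7; ring A at C11=C12 (metathesis) and C13–C14 (allylation); C1–C10, the bond shared by ring A and the ten-membered ring; the ester C14–O; then chain bonds C1–C2, C3–C4, C5=C6, C10=C11 and C8–C17.
Enabling feature: in ring A the array O–C14–C1(Me)–C10(H)–C11(Me)=C12 is a γ,δ-unsaturated carbonyl (Claisen) retron lying across the ring fusion. Tying C14 through oxygen to the allylic terminus C12′ unfolds the carbocycle C1–C10 into a 14-membered lactone of a linear hydroxy acid.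
Forward: the chain grows outward from a D-glucose-derived 3-ulose (C6–C10). Macrolactonisation gives the 14-membered lactone, one transannular Ireland–Claisen ring contraction gives the ten-membered ring with C1 and C10, allylation/RCM gives ring A, and the γ-lactone comes last.
Stereochemistry: C7 and C9 are bought, and C8 and C17 are relayed from them on the rigid furanose. C4 and C14 come from allylboranes, C2 from an oxazolidinone aldol, and C1 and C10 from C2 and C9 in the key step. The Z-C5=C6 bond is made inside a temporary seven-membered lactone (O9–C4) that is cleaved afterwards.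

Key step: step 18

Assumption: C12′ is the methylene carbon that holds the place of C12 until step 22; ketone 1 is used anhydrous; lactol 6 and diol 13 are epimer mixtures at centres that are destroyed later, so those centres are left undefined in the SMILES.

Step 1
Reactants: 1 1,2:5,6-di-O-isopropylidene-α-D-ribo-hexofuranos-3-ulose (sugar C1–C5 = C6–C10)
Product: 2 3-C-isopropenyl-1,2:5,6-di-O-isopropylidene-α-D-allofuranose (tertiary C8-OH on the α face)
Conditions: isopropenylMgBr, THF, −78 → 0 °C; H2O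
Reagents that add atoms: isopropenylmagnesium bromide CC(=C)[Mg]Br
Why: Grignard 1,2-addition; the cis-fused 1,2-acetonide shields the α face of the bicyclic ketone, so the nucleophile should enter from the β face and set C8 with its OH cis to O7, as in the target.

Step 2
Reactants: 2 3-C-isopropenyl allofuranose diacetonide
Product: 4 C8/C19 diol [3-C-((S)-1-hydroxypropan-2-yl) allofuranose diacetonide], via spiro oxaborolane 3 (not isolated)
Conditions: BH3·THF, THF, 0 °C → rt; then NaOH, H2O2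
Reagents that add atoms: borane (as BH3·THF) B (boron stays only in 3); hydrogen peroxide OO
Why: Hydroboration–oxidation; the C8-OH first forms an alkoxyborane that delivers B–H intramolecularly to C19/C17, and the rotamer that turns the C18 methyl away from the C10 side chain should place H-17 so that C17 has the target configuration.

Step 3
Reactants: 4 C8/C19 diol
Product: 5 C19 p-methoxybenzyl (PMB) ether with free tertiary C8-OH
Conditions: NaH, PMBCl, cat. Bu4NI, DMF, 0 °C
Reagents that add atoms: 4-methoxybenzyl chloride COc1ccc(CCl)cc1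
Why: Williamson etherification; the primary alkoxide is alkylated while the hindered tertiary C8-OH stays free.

Step 4
Reactants: 5 C19 PMB ether
Product: 6 2,3:5,6-di-O-isopropylidene lactol (acetonide now on O7/O8, anomeric C6-OH free, anomeric mixture)
Conditions: cat. TsOH·H2O, acetone, rt
Reagents that add atoms: none
Why: Acid-catalysed acetal migration under thermodynamic control; the all-cis O6/O7/O8 array lets the acetonide move onto the cis C7/C8 diol, which protects the tertiary alcohol and frees C6 without touching a stereocentre.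

Step 5
Reactants: 6 2,3:5,6-diacetonide lactol
Product: 7 open-chain C6-vinyl C9-alcohol (C7/C8 acetonide, terminal acetonide on C10, C19-OPMB)
Conditions: Ph3PCH3Br, KOtBu, THF, 0 °C → reflux
Reagents that add atoms: methylenetriphenylphosphorane C=P(c1ccccc1)(c1ccccc1)c1ccccc1 (generated from methyltriphenylphosphonium bromide C[P+](c1ccccc1)(c1ccccc1)c1ccccc1.[Br-])
Why: Wittig methylenation of the hydroxy-aldehyde form of the lactol, which opens the furanose and frees the former ring oxygen as the C9-OH.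

Step 6
Reactants: 7 C6-vinyl C9-alcohol
Product: 8 C9 methacrylate
Conditions: methacrylic anhydride, Et3N, DMAP, CH2Cl2, rt
Reagents that add atoms: methacrylic anhydride CC(=C)C(=O)OC(=O)C(C)=C
Why: DMAP-catalysed acylation of the only free hydroxyl; the ester is a temporary tether that brings in C4, C5 and C16.

Step 7
Reactants: 8 C9 methacrylate
Product: 9 seven-membered unsaturated lactone O9–C4(=O)–C5(Me)=C6–C7–C8–C9, cis-fused to the C7/C8 dioxolane
Conditions: Hoveyda–Grubbs II (5 mol %), toluene, 80 °C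
Reagents that add atoms: none
Why: Ring-closing metathesis; inside a seven-membered ring the new trisubstituted C5=C6 bond can only carry C4 and C7 on the same side, which fixes the Z geometry of the target.

Step 8
Reactants: 9 seven-membered lactone
Product: 10 (Z)-hydroxy enal (C4 aldehyde, free C9-OH)
Conditions: DIBAL-H (1.1 equiv), CH2Cl2, −78 °C; Rochelle salt
Reagents that add atoms: none
Why: DIBAL semi-reduction of a lactone through an aluminium hemiacetal that persists at −78 °C; it cleaves the temporary ring and should release the Z-enal without isomerisation.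

Step 9
Reactants: 10 (Z)-hydroxy enal
Product: 11 (4R)-homoallylic diol (C4-OH, C9-OH, terminal alkene C2=CH2)
Conditions: (+)-Ipc2B(allyl), Et2O, −78 °C; then NaOH, H2O2
Reagents that add atoms: (+)-B-allyldiisopinocampheylborane C=CCB([C@H]1C[C@H]2C[C@@H]([C@@H]1C)C2(C)C)[C@H]1C[C@H]2C[C@@H]([C@@H]1C)C2(C)C
Why: Brown allylation through a chair six-membered transition state; the reagent derived from (−)-α-pinene should give the (R) carbinol at C4 under reagent control.

Step 10
Reactants: 11 (4R)-homoallylic diol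
Product: 12 C4,C9 bis-TBS ether
Conditions: TBSOTf, 2,6-lutidine, CH2Cl2, 0 °C → rt
Reagents that add atoms: tert-butyldimethylsilyl triflate CC(C)(C)[Si](C)(C)OS(=O)(=O)C(F)(F)F
Why: Silylation of both secondary alcohols in one operation with the reactive silyl triflate; no stereocentre is touched.

Step 11
Reactants: 12 C4,C9 bis-TBS ether
Product: 14 C2 aldehyde, via terminal diol 13 (not isolated)
Conditions: cat. OsO4, NaIO4, 2,6-lutidine, dioxane/H2O, rt
Reagents that add atoms: osmium tetroxide O=[Os](=O)(=O)=O (oxygen donor, turned over by sodium periodate [Na+].[O-]I(=O)(=O)=O)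
Why: Lemieux–Johnson cleavage; osmylation should pick the unhindered monosubstituted alkene over the trisubstituted C5=C6 bond, which is flanked by two branched allylic C–O carbons.

Step 12
Reactants: 14 C2 aldehyde; 15 (S)-4-benzyl-3-propionyloxazolidin-2-one
Product: 17 syn-aldol imide with (2R)-OH and a (1S) methyl-bearing centre, via Z-boron enolate 16 (not isolated)
Conditions: 15, Bu2BOTf, Et3N, CH2Cl2, −78 → 0 °C; then 14, −78 °C; pH 7 buffer, MeOH, H2O2
Reagents that add atoms: dibutylboron triflate CCCCB(CCCC)OS(=O)(=O)C(F)(F)F (boron and butyl groups stay only in 16)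
Why: Evans syn aldol through a Zimmerman–Traxler chair; the (S)-auxiliary sets the (R) carbinol at C2, and the C1 centre formed with it is erased in step 18.

Step 13
Reactants: 17 syn-aldol imide
Product: 19 C10 aldehyde, via C10 glycol 18 (not isolated)
Conditions: H5IO6, EtOAc, rt
Reagents that add atoms: none
Why: Periodic acid hydrolyses the exposed terminal acetonide and cleaves the resulting glycol in the same flask (Malaprade cleavage); the fully substituted C7/C8 dioxolane should react much more slowly.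

Step 14
Reactants: 19 C10 aldehyde
Product: 20 (E)-enal C12′HO–C11(Me)=C10H
Conditions: Ph3P=C(CH3)CHO, toluene, 80 °C
Reagents that add atoms: 2-(triphenylphosphoranylidene)propanal CC(C=O)=P(c1ccccc1)(c1ccccc1)c1ccccc1
Why: Wittig olefination with a stabilised ylide, which should give the E-trisubstituted enal (C9 trans to C12′).

Step 15
Reactants: 20 (E)-enal
Product: 21 allylic alcohol imide (free C12′-OH and C2-OH)
Conditions: NaBH4, CeCl3·7H2O, MeOH, −78 °C
Reagents that add atoms: none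
Why: Luche 1,2-reduction; the aldehyde is reduced far faster than the imide at low temperature.

Step 16
Reactants: 21 allylic alcohol imide
Product: 23 seco acid (C14 acid, C2-OH, C12′-OH), via peroxy acid 22 (not isolated)
Conditions: LiOH, H2O2, THF/H2O, 0 °C; Na2SO3; dil. HCl
Reagents that add atoms: hydrogen peroxide OO (as lithium hydroperoxide)
Why: Hydroperoxide cleavage of the N-acyl oxazolidinone at the exocyclic carbonyl; the conditions should not epimerise or retro-aldolise the β-hydroxy acyl unit.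

Step 17
Reactants: 23 seco acid
Product: 24 14-membered lactone (ring: C14, O, C12′, C11, C10, C9 … C2, C1) with free C2-OH
Conditions: PPh3, DIAD, toluene (0.002 M), slow addition, 0 °C → rt
Reagents that add atoms: none
Why: Mitsunobu macrolactonisation; it activates the primary allylic alcohol rather than the acid, so the unprotected β-hydroxy acid cannot close to a β-lactone by acyl activation and the carboxylate displaces at the stereochemically silent C12′.

Step 18
Reactants: 24 14-membered lactone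
Product: 28 ten-membered ring acid [C1(Me)(CO2H) quaternary; C10 bears isopropenyl C11(C20)=C12′H2; (1S,10S)], via dilithio dianion 25 (not isolated), via bis-silyl ketene acetal 26 (not isolated), via silyl ester 27 (not isolated)
Conditions: LDA (3 equiv), THF, −78 → −20 °C; TMSCl, −78 °C; then → 65 °C; aq. citric acid
Reagents that add atoms: lithium diisopropylamide CC(C)N([Li])C(C)C (lithium stays only in 25); chlorotrimethylsilane C[Si](C)(C)Cl (silicon stays only in 26 and 27)
Why: Two equivalents of LDA give the C2-alkoxide/C1-enolate 25, whose O2–Li–O14 chelate holds C2 cis to the enolate oxygen; double silylation freezes this geometry in 26, which undergoes a concerted suprafacial [3,3]-sigmatropic shift (C1–C10 forms, O–C12′ breaks) to silyl ester 27, hydrolysed to 28 on work-up. The closest known reaction type is the Ireland–Claisen rearrangement in its alicyclic form, the four-atom ring contraction of macrocyclic allylic lactones to 2-alkenylcycloalkanecarboxylic acids, combined with chelation-controlled enolisation of β-hydroxy esters. The only ring closed is the ten-membered carbocycle C1–C10, formed by contraction of the 14-membered lactone through a six-centre chair C1–C14–O–C12′–C11–C10 in which the ring branches C2 (trans to the allyl oxygen) and C9 (E-alkene) are both equatorial, so that Me-15 and H-10 end up anti across the new bond as in the trans-fused target. At C1 the face is set by C2, because A(1,3) strain with the cis OSiMe3 group turns H-2 into the ketene acetal plane and C10 bonds anti to C3; at C10 the face is set by C9, because A(1,3) strain with the C20 methyl turns H-9 into the alkene plane and C1 bonds anti to the C9–O bond; these two preferences and the chair are mutually matched for (1S,10S). The step needs site-selective enolisation, secured because C1–H is the only acidic C–H (C19 is still a PMB ether); a single ketene acetal geometry, secured by the chelate; and chair over boat, which an eight-atom bridge should allow, unlike small-ring contractions that force the boat. The gain in going from ketene acetal to carboxylate should pay for the medium-ring strain, and the transition state already has the bicyclo[8.4.0] shape of the target, with the cis-dioxolane and the Z-alkene folding C2 and C9 toward each other.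

Step 19
Reactants: 28 ten-membered ring acid
Product: 29 C2,C14 diol (C14H2OH on C1)
Conditions: LiAlH4, THF, 0 °C → rt
Reagents that add atoms: none
Why: Hydride reduction of the carboxylic acid, helped by the neighbouring C2 alkoxide; silyl ethers, acetonide, PMB ether and alkenes are inert.

Step 20
Reactants: 29 C2,C14 diol
Product: 30 C14 aldehyde with free C2-OH
Conditions: cat. TEMPO, PhI(OAc)2, CH2Cl2, rt
Reagents that add atoms: none
Why: Oxoammonium (TEMPO) oxidation, which is selective for the primary over the hindered secondary alcohol; the aldehyde has no α-hydrogen and cannot epimerise or eliminate.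

Step 21
Reactants: 30 C14 aldehyde
Product: 31 (14S)-homoallylic alcohol (C14-OH, C13H2, C12H=CH2)
Conditions: (−)-Ipc2B(allyl), Et2O, −78 °C; then NaOH, H2O2
Reagents that add atoms: (−)-B-allyldiisopinocampheylborane C=CCB([C@@H]1C[C@@H]2C[C@H]([C@H]1C)C2(C)C)[C@@H]1C[C@@H]2C[C@H]([C@H]1C)C2(C)C
Why: Brown allylation under reagent control; the reagent derived from (+)-α-pinene should give the (S) carbinol at C14 with a tertiary-alkyl aldehyde.

Step 22
Reactants: 31 (14S)-homoallylic alcohol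
Product: 32 bicyclo[8.4.0] diol (ring A closed, C11=C12 trisubstituted)
Conditions: Grubbs II (5 mol %), CH2Cl2, reflux
Reagents that add atoms: none
Why: Ring-closing metathesis of the allyl and isopropenyl groups to a six-membered ring, which should outrun any reaction of the hindered ring alkene C5=C6.

Step 23
Reactants: 32 bicyclo[8.4.0] diol
Product: 33 tetraol (C2, C4, C9, C14-OH; acetonide and PMB kept)
Conditions: TBAF, THF, rt → 50 °C
Reagents that add atoms: none
Why: Fluoride-induced desilylation; acetonide and PMB ether are stable to fluoride.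

Step 24
Reactants: 33 tetraol
Product: 34 2,4,9,14-tetraacetate
Conditions: Ac2O, pyridine, DMAP, rt
Reagents that add atoms: acetic anhydride CC(=O)OC(C)=O
Why: DMAP-catalysed peracetylation; the tertiary O8 and O7 are still locked in the acetonide, so only the four secondary alcohols that carry acetate in the target can react.

Step 25
Reactants: 34 tetraacetate
Product: 35 C19 primary alcohol
Conditions: DDQ, CH2Cl2/pH 7 buffer, 0 °C
Reagents that add atoms: none
Why: Oxidative PMB cleavage by hydride abstraction from the electron-rich benzyl ether; acetates, acetonide and alkenes are inert.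

Step 26
Reactants: 35 C19 primary alcohol
Product: 36 C19 carboxylic acid
Conditions: cat. TEMPO, PhI(OAc)2 (2.2 equiv), MeCN/H2O, rt
Reagents that add atoms: water O
Why: TEMPO/PhI(OAc)2 oxidation of the only free alcohol to the acid through the aldehyde hydrate, under conditions too mild to epimerise C17.

Step 27
Reactants: 36 C19 carboxylic acid
Product: 38 CNP0206892.2 (target), via dihydroxy acid 37 (not isolated)
Conditions: TFA/H2O/CH2Cl2, 0 °C → rt
Reagents that add atoms: none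
Why: Acid hydrolysis of the acetonide followed by spontaneous γ-lactonisation; only O7 can close a five-membered ring because O9 is acetylated and O8 would give a β-lactone, so the tertiary C8-OH is left free.

Compound list
1 | 1,2:5,6-di-O-isopropylidene-α-D-ribo-hexofuranos-3-ulose | CC1(C)OC[C@@H](O1)[C@H]2O[C@@H]3OC(C)(C)O[C@@H]3C2=O | starting material
2 | 3-C-isopropenyl-1,2:5,6-di-O-isopropylidene-α-D-allofuranose | CC1(C)OC[C@@H](O1)[C@H]2O[C@@H]3OC(C)(C)O[C@@H]3[C@@]2(O)C(C)=C | intermediate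
3 | spiro oxaborolane (O8–BH–C19–C17–C8) | CC1(C)OC[C@@H](O1)[C@H]2O[C@@H]3OC(C)(C)O[C@@H]3[C@]24OBC[C@@H]4C | intermediate
4 | C8/C19 diol, 3-C-[(S)-1-hydroxypropan-2-yl] allofuranose diacetonide | CC1(C)OC[C@@H](O1)[C@H]2O[C@@H]3OC(C)(C)O[C@@H]3[C@@]2(O)[C@@H](C)CO | intermediate
5 | C19 PMB ether of 4 | CC1(C)OC[C@@H](O1)[C@H]2O[C@@H]3OC(C)(C)O[C@@H]3[C@@]2(O)[C@@H](C)COCc4ccc(OC)cc4 | intermediate
6 | 2,3:5,6-di-O-isopropylidene lactol, anomeric mixture | CC1(C)OC[C@@H](O1)[C@H]2OC(O)[C@@H]3OC(C)(C)O[C@]23[C@@H](C)COCc4ccc(OC)cc4 | intermediate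
7 | open-chain C6-vinyl C9-alcohol | CC1(C)OC[C@@H](O1)[C@@H](O)[C@@]2([C@@H](C)COCc3ccc(OC)cc3)OC(C)(C)O[C@H]2C=C | intermediate
8 | C9 methacrylate | CC1(C)OC[C@@H](O1)[C@@H](OC(=O)C(C)=C)[C@@]2([C@@H](C)COCc3ccc(OC)cc3)OC(C)(C)O[C@H]2C=C | intermediate
9 | seven-membered Z-lactone O9–C4(=O)–C5(Me)=C6 | CC1(C)OC[C@@H](O1)[C@H]2OC(=O)C(C)=C[C@@H]3OC(C)(C)O[C@]23[C@@H](C)COCc4ccc(OC)cc4 | intermediate
10 | (Z)-hydroxy enal | CC1(C)OC[C@@H](O1)[C@@H](O)[C@@]2([C@@H](C)COCc3ccc(OC)cc3)OC(C)(C)O[C@H]2/C=C(/C)C=O | intermediate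
11 | (4R)-homoallylic diol | CC1(C)OC[C@@H](O1)[C@@H](O)[C@@]2([C@@H](C)COCc3ccc(OC)cc3)OC(C)(C)O[C@H]2/C=C(/C)[C@H](O)CC=C | intermediate
12 | C4,C9 bis-TBS ether | CC1(C)OC[C@@H](O1)[C@@H](O[Si](C)(C)C(C)(C)C)[C@@]2([C@@H](C)COCc3ccc(OC)cc3)OC(C)(C)O[C@H]2/C=C(/C)[C@H](O[Si](C)(C)C(C)(C)C)CC=C | intermediate
13 | terminal diol (epimer mixture) | CC1(C)OC[C@@H](O1)[C@@H](O[Si](C)(C)C(C)(C)C)[C@@]2([C@@H](C)COCc3ccc(OC)cc3)OC(C)(C)O[C@H]2/C=C(/C)[C@H](O[Si](C)(C)C(C)(C)C)CC(O)CO | intermediate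
14 | C2 aldehyde | CC1(C)OC[C@@H](O1)[C@@H](O[Si](C)(C)C(C)(C)C)[C@@]2([C@@H](C)COCc3ccc(OC)cc3)OC(C)(C)O[C@H]2/C=C(/C)[C@H](O[Si](C)(C)C(C)(C)C)CC=O | intermediate
15 | (S)-4-benzyl-3-propionyloxazolidin-2-one | CCC(=O)N1[C@@H](Cc2ccccc2)COC1=O | starting material
16 | Z-dibutylboron enolate of 15 | C/C=C(\OB(CCCC)CCCC)N1[C@@H](Cc2ccccc2)COC1=O | intermediate
17 | syn-aldol imide | CC1(C)OC[C@@H](O1)[C@@H](O[Si](C)(C)C(C)(C)C)[C@@]2([C@@H](C)COCc3ccc(OC)cc3)OC(C)(C)O[C@H]2/C=C(/C)[C@H](O[Si](C)(C)C(C)(C)C)C[C@@H](O)[C@H](C)C(=O)N4[C@@H](Cc5ccccc5)COC4=O | intermediate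
18 | C10 glycol | OC[C@@H](O)[C@@H](O[Si](C)(C)C(C)(C)C)[C@@]1([C@@H](C)COCc2ccc(OC)cc2)OC(C)(C)O[C@H]1/C=C(/C)[C@H](O[Si](C)(C)C(C)(C)C)C[C@@H](O)[C@H](C)C(=O)N3[C@@H](Cc4ccccc4)COC3=O | intermediate
19 | C10 aldehyde | O=C[C@@H](O[Si](C)(C)C(C)(C)C)[C@@]1([C@@H](C)COCc2ccc(OC)cc2)OC(C)(C)O[C@H]1/C=C(/C)[C@H](O[Si](C)(C)C(C)(C)C)C[C@@H](O)[C@H](C)C(=O)N3[C@@H](Cc4ccccc4)COC3=O | intermediate
20 | (E)-enal | O=C/C(C)=C/[C@@H](O[Si](C)(C)C(C)(C)C)[C@@]1([C@@H](C)COCc2ccc(OC)cc2)OC(C)(C)O[C@H]1/C=C(/C)[C@H](O[Si](C)(C)C(C)(C)C)C[C@@H](O)[C@H](C)C(=O)N3[C@@H](Cc4ccccc4)COC3=O | intermediate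
21 | allylic alcohol imide | OC/C(C)=C/[C@@H](O[Si](C)(C)C(C)(C)C)[C@@]1([C@@H](C)COCc2ccc(OC)cc2)OC(C)(C)O[C@H]1/C=C(/C)[C@H](O[Si](C)(C)C(C)(C)C)C[C@@H](O)[C@H](C)C(=O)N3[C@@H](Cc4ccccc4)COC3=O | intermediate
22 | peroxy acid | OC/C(C)=C/[C@@H](O[Si](C)(C)C(C)(C)C)[C@@]1([C@@H](C)COCc2ccc(OC)cc2)OC(C)(C)O[C@H]1/C=C(/C)[C@H](O[Si](C)(C)C(C)(C)C)C[C@@H](O)[C@H](C)C(=O)OO | intermediate
23 | seco acid | OC/C(C)=C/[C@@H](O[Si](C)(C)C(C)(C)C)[C@@]1([C@@H](C)COCc2ccc(OC)cc2)OC(C)(C)O[C@H]1/C=C(/C)[C@H](O[Si](C)(C)C(C)(C)C)C[C@@H](O)[C@H](C)C(=O)O | intermediate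
24 | 14-membered lactone | O=C1OC/C(C)=C/[C@@H](O[Si](C)(C)C(C)(C)C)[C@@]2([C@@H](C)COCc3ccc(OC)cc3)OC(C)(C)O[C@H]2/C=C(/C)[C@H](O[Si](C)(C)C(C)(C)C)C[C@@H](O)[C@@H]1C | intermediate
25 | dilithio dianion (C2 alkoxide, C1=C14 enolate, C2 cis to OLi) | [Li]O/C(=C1/C)OC/C(C)=C/[C@@H](O[Si](C)(C)C(C)(C)C)[C@@]2([C@@H](C)COCc3ccc(OC)cc3)OC(C)(C)O[C@H]2/C=C(/C)[C@H](O[Si](C)(C)C(C)(C)C)C[C@H]1O[Li] | intermediate
26 | bis-silyl ketene acetal | C[Si](C)(C)O/C(=C1/C)OC/C(C)=C/[C@@H](O[Si](C)(C)C(C)(C)C)[C@@]2([C@@H](C)COCc3ccc(OC)cc3)OC(C)(C)O[C@H]2/C=C(/C)[C@H](O[Si](C)(C)C(C)(C)C)C[C@H]1O[Si](C)(C)C | intermediate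
27 | ring-contracted trimethylsilyl ester, C2-OTMS | C=C(C)[C@@H]1[C@@H](O[Si](C)(C)C(C)(C)C)[C@@]2([C@@H](C)COCc3ccc(OC)cc3)OC(C)(C)O[C@H]2/C=C(/C)[C@H](O[Si](C)(C)C(C)(C)C)C[C@@H](O[Si](C)(C)C)[C@@]1(C)C(=O)O[Si](C)(C)C | intermediate
28 | ten-membered ring acid | C=C(C)[C@@H]1[C@@H](O[Si](C)(C)C(C)(C)C)[C@@]2([C@@H](C)COCc3ccc(OC)cc3)OC(C)(C)O[C@H]2/C=C(/C)[C@H](O[Si](C)(C)C(C)(C)C)C[C@@H](O)[C@@]1(C)C(=O)O | intermediate
29 | C2,C14 diol | C=C(C)[C@@H]1[C@@H](O[Si](C)(C)C(C)(C)C)[C@@]2([C@@H](C)COCc3ccc(OC)cc3)OC(C)(C)O[C@H]2/C=C(/C)[C@H](O[Si](C)(C)C(C)(C)C)C[C@@H](O)[C@@]1(C)CO | intermediate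
30 | C14 aldehyde | C=C(C)[C@@H]1[C@@H](O[Si](C)(C)C(C)(C)C)[C@@]2([C@@H](C)COCc3ccc(OC)cc3)OC(C)(C)O[C@H]2/C=C(/C)[C@H](O[Si](C)(C)C(C)(C)C)C[C@@H](O)[C@@]1(C)C=O | intermediate
31 | (14S)-homoallylic alcohol | C=C(C)[C@@H]1[C@@H](O[Si](C)(C)C(C)(C)C)[C@@]2([C@@H](C)COCc3ccc(OC)cc3)OC(C)(C)O[C@H]2/C=C(/C)[C@H](O[Si](C)(C)C(C)(C)C)C[C@@H](O)[C@@]1(C)[C@@H](O)CC=C | intermediate
32 | bicyclo[8.4.0] diol | O[C@H]1CC=C(C)[C@@H]2[C@@H](O[Si](C)(C)C(C)(C)C)[C@@]3([C@@H](C)COCc4ccc(OC)cc4)OC(C)(C)O[C@H]3/C=C(/C)[C@H](O[Si](C)(C)C(C)(C)C)C[C@@H](O)[C@@]12C | intermediate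
33 | tetraol | O[C@H]1CC=C(C)[C@@H]2[C@@H](O)[C@@]3([C@@H](C)COCc4ccc(OC)cc4)OC(C)(C)O[C@H]3/C=C(/C)[C@H](O)C[C@@H](O)[C@@]12C | intermediate
34 | 2,4,9,14-tetraacetate | CC(=O)O[C@H]1CC=C(C)[C@@H]2[C@@H](OC(C)=O)[C@@]3([C@@H](C)COCc4ccc(OC)cc4)OC(C)(C)O[C@H]3/C=C(/C)[C@H](OC(C)=O)C[C@@H](OC(C)=O)[C@@]12C | intermediate
35 | C19 primary alcohol | CC(=O)O[C@H]1CC=C(C)[C@@H]2[C@@H](OC(C)=O)[C@@]3([C@@H](C)CO)OC(C)(C)O[C@H]3/C=C(/C)[C@H](OC(C)=O)C[C@@H](OC(C)=O)[C@@]12C | intermediate
36 | C19 carboxylic acid | CC(=O)O[C@H]1CC=C(C)[C@@H]2[C@@H](OC(C)=O)[C@@]3([C@@H](C)C(=O)O)OC(C)(C)O[C@H]3/C=C(/C)[C@H](OC(C)=O)C[C@@H](OC(C)=O)[C@@]12C | intermediate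
37 | C7,C8-dihydroxy acid | CC(=O)O[C@H]1CC=C(C)[C@@H]2[C@@H](OC(C)=O)[C@@]([C@@H](C)C(=O)O)(O)[C@@H](O)/C=C(/C)[C@H](OC(C)=O)C[C@@H](OC(C)=O)[C@@]12C | intermediate
38 | CNP0206892.2 | CC(=O)O[C@H]1CC=C(C)[C@@H]2[C@@H](OC(C)=O)[C@@]3(O)[C@H](/C=C(/C)[C@H](OC(C)=O)C[C@@H](OC(C)=O)[C@@]12C)OC(=O)[C@@H]3C | target

Total step count: 27. Longest linear sequence: 27 steps, from 1. Compound 15 and all reagents are purchased.

Steps most likely to fail

Step 18. Enolisation of the hindered C1–H may be slow, the fully substituted ketene acetal may form with poor geometry, or the shift may be sluggish or unselective at C1. The fallback separates the quaternary centre from the ring contraction. It sets out from 14 and returns at 29.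
- A Mukaiyama aldol of 14 with 1-(tert-butyldimethylsilyloxy)-1-methoxyethene and BF3·OEt2 relies on 1,3-anti induction by the C4 silyl ether. It would give the des-methyl β-hydroxy methyl ester F1.
- Periodic acid would give the C10 aldehyde F2, the stabilised ylide of step 14 the (E)-enal F3, and Luche reduction the allylic alcohol F4.
- LiOH would give the seco acid F5, and Mitsunobu closure the des-methyl 14-membered lactone F6.
- The same Ireland–Claisen contraction, now through a less hindered trisubstituted ketene acetal, would give the ring-contracted acid F7. It carries C10 as in the target and a C1–H.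
- TMSCHN2 would give the methyl ester F8.
- Fráter–Seebach methylation (LDA, then MeI) of its chelated dianion should bring the methyl group in anti to C3, which is the C1 configuration of the target. This would give the quaternary methyl ester F9.
- LiAlH4 reduces F9 to 29.

Step 17. The activated allylic alcohol may eliminate or be attacked at the wrong terminus, the C2-OH may compete for activation, or oligomers may form. The fallback switches from alcohol activation to acyl activation on a C2-protected seco acid. It sets out from 20 and returns at 24.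
- TESOTf/2,6-lutidine would give the C2 triethylsilyl ether enal F10.
- Luche reduction would give the allylic alcohol F11, and LiOH/H2O2 the protected seco acid F12.
- Yamaguchi macrolactonisation (2,4,6-trichlorobenzoyl chloride, Et3N, then DMAP, toluene, high dilution) would give the C2-OTES lactone F13.
- HF·pyridine converts F13 selectively into 24.

Step 7. The metathesis of an electron-poor 1,1-disubstituted alkene with a hindered allylic alkene may stall or lead to dimers. The fallback gives up the temporary ring and sets the Z-alkene by olefination. It sets out from 7 and returns at 12.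
- TBSOTf would give the C9 silyl ether F14, and Lemieux–Johnson cleavage the C6 aldehyde F15.
- Stork–Zhao olefination with Ph3P=C(I)CH3 would give the (Z)-vinyl iodide F16.
- Iodine–lithium exchange (t-BuLi) followed by DMF would give, with retention of geometry, the (Z)-enal F17.
- (+)-Ipc2B(allyl) would give the (4R)-homoallylic alcohol F18, and TBSOTf then gives 12.

Further compounds
F1 | step 18 | des-methyl β-hydroxy methyl ester | CC1(C)OC[C@@H](O1)[C@@H](O[Si](C)(C)C(C)(C)C)[C@@]2([C@@H](C)COCc3ccc(OC)cc3)OC(C)(C)O[C@H]2/C=C(/C)[C@H](O[Si](C)(C)C(C)(C)C)C[C@@H](O)CC(=O)OC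
F2 | step 18 | des-methyl C10 aldehyde | O=C[C@@H](O[Si](C)(C)C(C)(C)C)[C@@]1([C@@H](C)COCc2ccc(OC)cc2)OC(C)(C)O[C@H]1/C=C(/C)[C@H](O[Si](C)(C)C(C)(C)C)C[C@@H](O)CC(=O)OC
F3 | step 18 | des-methyl (E)-enal | O=C/C(C)=C/[C@@H](O[Si](C)(C)C(C)(C)C)[C@@]1([C@@H](C)COCc2ccc(OC)cc2)OC(C)(C)O[C@H]1/C=C(/C)[C@H](O[Si](C)(C)C(C)(C)C)C[C@@H](O)CC(=O)OC
F4 | step 18 | des-methyl allylic alcohol | OC/C(C)=C/[C@@H](O[Si](C)(C)C(C)(C)C)[C@@]1([C@@H](C)COCc2ccc(OC)cc2)OC(C)(C)O[C@H]1/C=C(/C)[C@H](O[Si](C)(C)C(C)(C)C)C[C@@H](O)CC(=O)OC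
F5 | step 18 | des-methyl seco acid | OC/C(C)=C/[C@@H](O[Si](C)(C)C(C)(C)C)[C@@]1([C@@H](C)COCc2ccc(OC)cc2)OC(C)(C)O[C@H]1/C=C(/C)[C@H](O[Si](C)(C)C(C)(C)C)C[C@@H](O)CC(=O)O
F6 | step 18 | des-methyl 14-membered lactone | O=C1OC/C(C)=C/[C@@H](O[Si](C)(C)C(C)(C)C)[C@@]2([C@@H](C)COCc3ccc(OC)cc3)OC(C)(C)O[C@H]2/C=C(/C)[C@H](O[Si](C)(C)C(C)(C)C)C[C@@H](O)C1
F7 | step 18 | ring-contracted acid with C1–H | C=C(C)[C@@H]1[C@@H](O[Si](C)(C)C(C)(C)C)[C@@]2([C@@H](C)COCc3ccc(OC)cc3)OC(C)(C)O[C@H]2/C=C(/C)[C@H](O[Si](C)(C)C(C)(C)C)C[C@@H](O)[C@H]1C(=O)O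
F8 | step 18 | methyl ester of F7 | C=C(C)[C@@H]1[C@@H](O[Si](C)(C)C(C)(C)C)[C@@]2([C@@H](C)COCc3ccc(OC)cc3)OC(C)(C)O[C@H]2/C=C(/C)[C@H](O[Si](C)(C)C(C)(C)C)C[C@@H](O)[C@H]1C(=O)OC
F9 | step 18 | quaternary methyl ester (methyl ester of 28) | C=C(C)[C@@H]1[C@@H](O[Si](C)(C)C(C)(C)C)[C@@]2([C@@H](C)COCc3ccc(OC)cc3)OC(C)(C)O[C@H]2/C=C(/C)[C@H](O[Si](C)(C)C(C)(C)C)C[C@@H](O)[C@@]1(C)C(=O)OC
F10 | step 17 | C2 triethylsilyl ether enal | O=C/C(C)=C/[C@@H](O[Si](C)(C)C(C)(C)C)[C@@]1([C@@H](C)COCc2ccc(OC)cc2)OC(C)(C)O[C@H]1/C=C(/C)[C@H](O[Si](C)(C)C(C)(C)C)C[C@@H](O[Si](CC)(CC)CC)[C@H](C)C(=O)N3[C@@H](Cc4ccccc4)COC3=O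
F11 | step 17 | C2-OTES allylic alcohol imide | OC/C(C)=C/[C@@H](O[Si](C)(C)C(C)(C)C)[C@@]1([C@@H](C)COCc2ccc(OC)cc2)OC(C)(C)O[C@H]1/C=C(/C)[C@H](O[Si](C)(C)C(C)(C)C)C[C@@H](O[Si](CC)(CC)CC)[C@H](C)C(=O)N3[C@@H](Cc4ccccc4)COC3=O
F12 | step 17 | C2-OTES seco acid | OC/C(C)=C/[C@@H](O[Si](C)(C)C(C)(C)C)[C@@]1([C@@H](C)COCc2ccc(OC)cc2)OC(C)(C)O[C@H]1/C=C(/C)[C@H](O[Si](C)(C)C(C)(C)C)C[C@@H](O[Si](CC)(CC)CC)[C@H](C)C(=O)O
F13 | step 17 | C2-OTES 14-membered lactone | O=C1OC/C(C)=C/[C@@H](O[Si](C)(C)C(C)(C)C)[C@@]2([C@@H](C)COCc3ccc(OC)cc3)OC(C)(C)O[C@H]2/C=C(/C)[C@H](O[Si](C)(C)C(C)(C)C)C[C@@H](O[Si](CC)(CC)CC)[C@@H]1C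
F14 | step 7 | C9 silyl ether of 7 | CC1(C)OC[C@@H](O1)[C@@H](O[Si](C)(C)C(C)(C)C)[C@@]2([C@@H](C)COCc3ccc(OC)cc3)OC(C)(C)O[C@H]2C=C
F15 | step 7 | C6 aldehyde | CC1(C)OC[C@@H](O1)[C@@H](O[Si](C)(C)C(C)(C)C)[C@@]2([C@@H](C)COCc3ccc(OC)cc3)OC(C)(C)O[C@H]2C=O
F16 | step 7 | (Z)-vinyl iodide | CC1(C)OC[C@@H](O1)[C@@H](O[Si](C)(C)C(C)(C)C)[C@@]2([C@@H](C)COCc3ccc(OC)cc3)OC(C)(C)O[C@H]2/C=C(/C)I
F17 | step 7 | (Z)-enal with C9-OTBS | CC1(C)OC[C@@H](O1)[C@@H](O[Si](C)(C)C(C)(C)C)[C@@]2([C@@H](C)COCc3ccc(OC)cc3)OC(C)(C)O[C@H]2/C=C(/C)C=O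
F18 | step 7 | (4R)-homoallylic alcohol with C9-OTBS | CC1(C)OC[C@@H](O1)[C@@H](O[Si](C)(C)C(C)(C)C)[C@@]2([C@@H](C)COCc3ccc(OC)cc3)OC(C)(C)O[C@H]2/C=C(/C)[C@H](O)CC=C
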